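The readings were generated by integration from invented constants; noise was put on by code.

At its last reading, 12.0 h, the dawn run held 49% of its free monomer, so c(free monomer) stood at 0.0367 M. It had been 61% at 6.00 h, so it was still falling, and I read that figure as an upper bound on the floor, the equilibrium monomer concentration under which I took chains not to grow. The autumn run gave a second way: at 12.0 h it showed 0% in chains at c(free monomer) = 0.0313 M, a bound from below. Autumn had also lost 2.72 mM of free monomer against 2.5 mM of protic impurity, so I counted one monomer lost per impurity. The two ways parted by 0.00540 M. Dawn was the one that cheated, being unfinished, but autumn gave a bound and no value, so I took the middle, 0.0340 M, as a reading.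

common to all: initiator 3.3 mol%
- autumn: free monomer 0.034 M; protic impurity 2.5 mM; run made earlier
- dawn: free monomer 0.075 M; protic impurity 2.5 mM; run made earlier
- north: free monomer 0.050 M; protic impurity 2.50 mM; time 15 h
- south-west: free monomer 0.050 M; protic impurity 2.50 mM; time 4.0 h

| run | time / h | monomer in chains / % | free monomer / % |
|---|---|---|---|
| autumn | 1.00 | 4 | 98 |
| autumn | 3.00 | 0 | 92 |
| autumn | 6.00 | 0 | 94 |
| autumn | 8.00 | 0 | 95 |
| autumn | 12.0 | 0 | 92 |
| dawn | 1.00 | 6 | 89 |
| dawn | 2.00 | 13 | 85 |
| dawn | 3.00 | 18 | 76 |
| dawn | 6.00 | 33 | 61 |
| dawn | 12.0 | 46 | 49 |

(standard deviation of a reading: 2 percentage points)

* which of the two ends with the longer chains by the average number of monomer units in a chain (chains begun, living or dead) ("neither" if they lie within 10%) (north / south-west / neither)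
* average number of monomer units in a chain (chains begun, living or dead) at the end, north
* average number of monomer units in a chain (chains begun, living or dead) at the end, south-west

- the average divides the monomer in chains by the number of chains begun, living and dead together
- the earlier runs do not show the number of chains; that part of a forecast is a guess

North and south-west had the same charge, so I took the charge less the floor less the protic impurity, 0.0135 M, as the room, the monomer that can stand in chains. Initiator, at 1.65 mM, was charged in less than the protic impurity. Guessing one chain per initiator, a full room meant 8.17 units, and fewer chains in the same room meant longer ones. Dawn's own room, 0.0385 M, was 35.1% filled at 3.00 h and 64.3% at 6.00 h. So, lending both flasks dawn's pace as a rough guess, I expected north near 8.17 units at 15 h, and south-west, at 4.0 h, between 2.87 and 5.26 units.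

The forecast said north, with 7 and 3 units, on the words “I take one chain per initiator”.

The flask gave north, with 9.10 units in north and 4.34 in south-west.

    free monomer + initiator → living end + monomer in chains (k = 14.1 L mol⁻¹ h⁻¹)
    free monomer + living end → monomer in chains + living end, rate k2*[living end]*[free monomer] (k = 99.6 L mol⁻¹ h⁻¹)
    monomer in chains + living end → free monomer + living end, rate k3*[living end] as long as [monomer in chains] is above zero (k = 3.47 h⁻¹)
    protic impurity + free monomer → quenched substrate (k = 6.52 L mol⁻¹ h⁻¹)
    initiator → spent initiator (k = 0.275 h⁻¹)

North's length stood above my full-room figure, although its 0.0107 M in chains at 15.0 h was less than the room. At the start of south-west, initiator entered chains 2.6 times as fast as it became spent initiator, and north ended with 0.00117 M of living end beside 4.77 × 10⁻⁴ M of spent initiator, together the charge. For one more flask, like south-west but with 0.20 M of free monomer, the room came to 0.163 M, or 81.5% of its free monomer charged. At 4.00 h that flask held 72.5% of its free monomer charged in chains, less than that room, at 24.4 units.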